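The ratio I carry through these flasks is how readily the partner takes the starting material against how readily it takes the protic impurity, each per unit of its own concentration. Let a be the fraction of starting material left and h the fraction of protic impurity left, in one flask at one moment.

| flask | starting material | partner | protic impurity | temperature | remark | time |
|---|---|---|---|---|---|---|
| Thursday's | 0.052 M | 0.55 equiv | 0.026 M | −20 °C | run made earlier |  |
| spring | 0.052 M | 1.10 equiv | 0.0260 M | −20 °C |  | 3.0 d |
| autumn | 0.052 M | 1.10 equiv | 0.0260 M | 20 °C |  | 3.0 d |
| dawn | 0.052 M | 1.10 equiv | 0.0260 M | 0 °C |  | 3.0 d |

Thursday's run (percent of the starting material charged)

| time / h | product / % | starting material / % |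
|---|---|---|
| 2.00 | 6 | 80 |
| 5.00 | 22 | 66 |
| 10.0 | 34 | 62 |
| 15.0 | 40 | 60 |

(each reading ± 2 percentage points)

- the numbers in the tables scatter by 2 percentage points (one standard deviation)
- a reading or a percentage of product counts all its forms, free or not
- the earlier runs do not show what temperature does; that part of a forecast is a guess

- the best flask by amount of product, in percent of the starting material charged; "all alike" if 1.5 percentage points covers them all (spring / autumn / dawn / all alike)
- amount of product at the end, in percent of the starting material charged, spring
- amount of product at the end, in percent of the starting material charged, autumn
- amount of product at the end, in percent of the starting material charged, dawn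

I assume that each loss is first order in the partner and first order in its own substrate. The partner then cancels from the ratio of the two fractional losses, so ln a = s ln h at any moment of a run at one temperature, where s is the ratio just named.

I treat Thursday's last reading as that run's end, because the starting material moves from 62% to 60% between 10.0 h and 15.0 h, which is the size of the scatter. So Thursday's a is 60%. The partner charged was 0.55 equiv, and what did not reach the starting material is 15.0% of the starting material charged. I assume that this share went to the protic impurity, whose charge is r = 0.500 of the starting material charge, so Thursday's h is 70.0%. That gives the selectivity factor s = ln a / ln h = 1.43, a reading that carries the scatter.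

Spring has E = 1.10 equiv of partner, and two versions of it can be solved in the head. If s were one, a equals h and the product is E/(1 + r) in percent, 73.3%. If s were huge, the impurity waits and the partner covers all the starting material, giving 100%. Spring lies between, since s is above one.

If the partner reacts to the end, the balance says that the fraction of starting material used plus r times the fraction of impurity used equals E. I try h = 0.350, so a = h^s = 22.2%, and the partner used is 1.10 equiv, which meets the charge. I commit to 77.8% of product. The 3.0 d is 4.80 times Thursday's last reading, so I count spring as finished. For autumn and dawn I guess the same s, hence all alike.

The forecast says 75% for spring, 74% for autumn and 75% for dawn, lower than mine for spring, and all alike, noting that “Only selectivity could shift with temperature”.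

The flasks give 79.9% in spring, 81.0% in autumn and 80.6% in dawn, a spread of 1 percentage point, so all alike. My figure stands 2.1 points below spring.

    starting material + partner → intermediate + released group (k = 0.0860 M⁻¹ min⁻¹, Ea = 50.0 kJ mol⁻¹)
    partner + protic impurity → quenched reagent (k = 0.0480 M⁻¹ min⁻¹, Ea = 49.0 kJ mol⁻¹)
    partner + product ⇌ idle adduct, settled at all times (K = 12.0 M⁻¹, ΔH = −51.0 kJ mol⁻¹)
    intermediate → product (k = 0.00760 min⁻¹, Ea = 81.0 kJ mol⁻¹)
    (constants at −20 °C)

In dawn the partner is used by the starting material 3.7 times as fast as by the protic impurity just after the start, and 2.8 times as fast at 0.0244 d. At 3.00 d dawn holds 0% of its partner, the limiting reagent, with 19% of starting material and 41% of impurity still there. For dawn's neighbour, charged with 0.660 equiv of partner, my s, read at −20 °C, nearly meets the balance at h = 0.630, which uses 0.669 equiv and gives 48.4% of product; that flask ends with 50.3%.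

The runs stem from a simulated flask for an exercise, noise included.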